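**Retrosynthetic overview**

- The target comes from one protected precursor by a single acidolysis: three tert-butyl esters fall off and a pivalaldehyde acetal that masks the tertiary OH and the CH2CO2H arm is hydrolysed.
- Key step: Michael addition of the enolate of the complete trienyl γ-lactone to a chiral, malate-derived 1,3-dioxin-4-one that already carries the isocitrate ester. It forms the quaternary C–C bond and both citrate stereocentres at once, with no aldol onto a keto ester and no esterification of a hindered tertiary acid.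
- The dioxinone acid and the isocitrate alcohol both come from (S)-malic acid: the first by self-regeneration of the stereocentre (cis-dioxanone, then dioxinone), the second by Fráter–Seebach alkylation; they are joined while the acid is still sp2-bound.
- The trienyl lactone comes from Julia–Kocienski olefination of a lactone aldehyde with a skipped-diene sulfone (alkyne coupling, then Lindlar reduction).
- Rings: ring A (the γ-lactone) is bought preformed and never opened; ring B (the temporary dioxanone/dioxinone) is closed in step 4 and opened in step 15.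

Assumption: the SMILES is read literally as lactone C3 = S and C5 = S (trans), citrate quaternary carbon = R, isocitrate part (1S,2R), side chain 1E,5Z,8Z, all four carboxylic acids free.

**Route**

Step 1
Reactants: 1 (S)-malic acid
Product: 2 di-tert-butyl (2S)-2-hydroxybutanedioate
Conditions: O-tert-butyl-N,N'-diisopropylisourea (2.5 equiv), CH2Cl2, rt, 24 h
Reagents that add atoms: O-tert-butyl-N,N'-diisopropylisourea, CC(C)NC(=NC(C)C)OC(C)(C)C
Why: Isourea esterification transfers tert-butyl to both carboxylic acids under neutral conditions and leaves the secondary alcohol and the stereocentre untouched.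

Step 2
Reactants: 2 di-tert-butyl (2S)-2-hydroxybutanedioate; 3 tert-butyl bromoacetate
Product: 5 tri-tert-butyl (1S,2R)-1-hydroxypropane-1,2,3-tricarboxylate, via dilithium alkoxide enolate 4 (not isolated)
Conditions: LiN(SiMe3)2 (2.2 equiv), THF, −78 to −20 °C; then 3, −78 to −10 °C
Reagents that add atoms: none
Why: Fráter–Seebach alkylation: the chelated dilithium alkoxide enolate is alkylated anti to the carbinol substituent, which sets the new centre as R (anti, isocitrate 2S,3R) while the malate centre is retained.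

Step 3
Reactants: 1 (S)-malic acid
Product: 8 (3S)-3-hydroxy-4-oxo-4-[2-(trimethylsilyl)ethoxy]butanoic acid, via trifluoroacetylated malic anhydride 6 (not isolated), via trifluoroacetylated monoester 7 (not isolated)
Conditions: (CF3CO)2O, 0 °C to rt, evaporate; Me3SiCH2CH2OH, CH2Cl2, 0 °C to rt; then MeOH, rt
Reagents that add atoms: 2-(trimethylsilyl)ethanol, C[Si](C)(C)CCO
Why: Regioselective alcoholysis of the O-trifluoroacetyl malic anhydride (Miller monoesterification) occurs at the carbonyl next to the acyloxy-bearing carbon, giving the 1-monoester and leaving the β-hydroxy acid unit free with the stereocentre untouched.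

Step 4
Reactants: 8 (3S)-3-hydroxy-4-oxo-4-[2-(trimethylsilyl)ethoxy]butanoic acid
Product: 9 2-(trimethylsilyl)ethyl (2R,4S)-2-tert-butyl-6-oxo-1,3-dioxane-4-carboxylate
Conditions: tBuCHO, TsOH·H2O (5 mol%), CH2Cl2, reflux, 4 Å molecular sieves; cis isomer purified by chromatography
Reagents that add atoms: 2,2-dimethylpropanal (pivalaldehyde), CC(C)(C)C=O
Why: Acid-catalysed acetalisation of a β-hydroxy acid (Seebach dioxanone formation) gives the thermodynamically preferred cis-diequatorial 1,3-dioxan-4-one, so the (S) malate centre fixes the new acetal centre as R.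

Step 5
Reactants: 9 2-(trimethylsilyl)ethyl (2R,4S)-2-tert-butyl-6-oxo-1,3-dioxane-4-carboxylate
Product: 11 2-(trimethylsilyl)ethyl (2R)-2-tert-butyl-4-oxo-4H-1,3-dioxine-6-carboxylate, via ring bromide 10 (not isolated)
Conditions: NBS, AIBN (5 mol%), PhCF3, 80 °C; then Et3N, CH2Cl2, 0 °C
Reagents that add atoms: none
Why: Wohl–Ziegler radical bromination at the captodative C–H (alpha to the ring oxygen and the ester) followed by E2 loss of HBr gives the dioxinone, which erases the malate centre while the acetal centre keeps the chirality (self-regeneration of stereocentres).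

Step 6
Reactants: 11 2-(trimethylsilyl)ethyl (2R)-2-tert-butyl-4-oxo-4H-1,3-dioxine-6-carboxylate
Product: 12 (2R)-2-tert-butyl-4-oxo-4H-1,3-dioxine-6-carboxylic acid
Conditions: Bu4NF, AcOH (1:1), THF, 0 °C to rt
Reagents that add atoms: none
Why: Fluoride-induced β-elimination of the 2-(trimethylsilyl)ethyl ester frees the acid under buffered conditions that leave the acyl acetal and its stereocentre intact.

Step 7
Reactants: 12 (2R)-2-tert-butyl-4-oxo-4H-1,3-dioxine-6-carboxylic acid; 5 tri-tert-butyl (1S,2R)-1-hydroxypropane-1,2,3-tricarboxylate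
Product: 13 tri-tert-butyl (1S,2R)-1-{[(2R)-2-tert-butyl-4-oxo-4H-1,3-dioxine-6-carbonyl]oxy}propane-1,2,3-tricarboxylate
Conditions: N,N'-diisopropylcarbodiimide, DMAP (10 mol%), CH2Cl2, 0 °C to rt
Reagents that add atoms: none
Why: Steglich esterification of an unhindered sp2-bound acid with the secondary isocitrate alcohol installs the ester that would be very hindered to make once the neighbouring carbon is quaternary, and no stereocentre is touched.

Step 8
Reactants: 14 pent-4-yn-1-ol; 15 1-bromooct-2-yne
Product: 16 trideca-4,7-diyn-1-ol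
Conditions: CuI (10 mol%), Bu4NCl, Na2CO3, DMF, rt
Reagents that add atoms: none
Why: Copper-catalysed coupling of a terminal alkyne with a propargylic bromide (SN2 of the copper acetylide) gives the skipped diyne without protecting the alcohol.

Step 9
Reactants: 16 trideca-4,7-diyn-1-ol
Product: 17 (4Z,7Z)-trideca-4,7-dien-1-ol
Conditions: H2 (1 atm), Pd/CaCO3 poisoned with Pb(OAc)2 (Lindlar catalyst), quinoline, EtOAc, rt
Reagents that add atoms: none
Why: Lindlar semihydrogenation delivers hydrogen syn to each alkyne and so sets both Z double bonds.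

Step 10
Reactants: 17 (4Z,7Z)-trideca-4,7-dien-1-ol
Product: 18 1-phenyl-5-{[(4Z,7Z)-trideca-4,7-dien-1-yl]sulfanyl}-1H-tetrazole
Conditions: 1-phenyl-1H-tetrazole-5-thiol, PPh3, DIAD, THF, 0 °C to rt
Reagents that add atoms: 1-phenyl-1H-tetrazole-5-thiol, Sc1nnnn1-c1ccccc1
Why: Mitsunobu thioetherification of the primary alcohol with the acidic tetrazole thiol proceeds without touching the Z-alkenes.

Step 11
Reactants: 18 1-phenyl-5-{[(4Z,7Z)-trideca-4,7-dien-1-yl]sulfanyl}-1H-tetrazole
Product: 19 1-phenyl-5-{[(4Z,7Z)-trideca-4,7-dien-1-yl]sulfonyl}-1H-tetrazole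
Conditions: H2O2 (30% aq), (NH4)6Mo7O24·4H2O (10 mol%), EtOH, 0 °C to rt
Reagents that add atoms: hydrogen peroxide, OO
Why: Molybdate-catalysed peroxide oxidation takes the sulfide to the sulfone much faster than it epoxidises isolated Z-alkenes.

Step 12
Reactants: 20 (5S)-5-(hydroxymethyl)oxolan-2-one
Product: 21 (2S)-5-oxooxolane-2-carbaldehyde
Conditions: Dess–Martin periodinane, CH2Cl2, 0 °C to rt; used at once
Reagents that add atoms: none
Why: Dess–Martin oxidation of the primary alcohol under non-basic conditions preserves the oxygen-bearing stereocentre, which becomes C5 of the target lactone.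

Step 13
Reactants: 19 1-phenyl-5-{[(4Z,7Z)-trideca-4,7-dien-1-yl]sulfonyl}-1H-tetrazole; 21 (2S)-5-oxooxolane-2-carbaldehyde
Product: 23 (5S)-5-[(1E,5Z,8Z)-tetradeca-1,5,8-trien-1-yl]oxolan-2-one, via potassium sulfonyl carbanion 22 (not isolated)
Conditions: KN(SiMe3)2, DME, −60 °C; then 21, −60 °C to rt
Reagents that add atoms: none
Why: Julia–Kocienski olefination: the sulfonyl carbanion adds to the aldehyde, and Smiles rearrangement with anti-elimination gives the E-alkene, while the lactone stereocentre comes unchanged from 20.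

Step 14
Reactants: 23 (5S)-5-[(1E,5Z,8Z)-tetradeca-1,5,8-trien-1-yl]oxolan-2-one; 13 tri-tert-butyl (1S,2R)-1-{[(2R)-2-tert-butyl-4-oxo-4H-1,3-dioxine-6-carbonyl]oxy}propane-1,2,3-tricarboxylate
Product: 25 tri-tert-butyl (1S,2R)-1-[({(2R,4R)-2-tert-butyl-6-oxo-4-[(3S,5S)-2-oxo-5-[(1E,5Z,8Z)-tetradeca-1,5,8-trien-1-yl]oxolan-3-yl]-1,3-dioxan-4-yl}carbonyl)oxy]propane-1,2,3-tricarboxylate, via lithium lactone enolate 24 (not isolated)
Conditions: LiN(iPr)2 (0.98 equiv), THF, −78 °C; then 13, −78 °C; AcOH quench at −78 °C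
Reagents that add atoms: none
Why: Proposed new method: the lithium enolate of 23 adds in Michael fashion to the oxygen-bearing ring carbon of the doubly activated dioxinone 13 (the electrophilic end of the vinylogous carbonate, as in addition–elimination at alkoxyfumarates and in Seebach's cuprate additions to 2-tert-butyl-6-methyl-1,3-dioxin-4-one), the enolate reacting on its face anti to the trienyl group (3,5-trans lactone, C3 = S) and the dioxinone on its face anti to the tert-butyl group (new quaternary centre = R, the carbon bond taking the place of the former malate hydrogen), and the cold acid quench protonates the dioxanone enolate before it can ring-open by β-elimination; the closest known reaction types are ester-enolate Michael additions and conjugate additions to chiral 1,3-dioxin-4-ones.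

Step 15
Reactants: 25 tri-tert-butyl (1S,2R)-1-[({(2R,4R)-2-tert-butyl-6-oxo-4-[(3S,5S)-2-oxo-5-[(1E,5Z,8Z)-tetradeca-1,5,8-trien-1-yl]oxolan-3-yl]-1,3-dioxan-4-yl}carbonyl)oxy]propane-1,2,3-tricarboxylate
Product: 26 (1S,2R)-1-({(2R)-3-carboxy-2-hydroxy-2-[(3S,5S)-2-oxo-5-[(1E,5Z,8Z)-tetradeca-1,5,8-trien-1-yl]oxolan-3-yl]propanoyl}oxy)propane-1,2,3-tricarboxylic acid
Conditions: CF3CO2H/H2O (9:1), CH2Cl2, 0 °C to rt
Reagents that add atoms: none
Why: Acidolysis of the three tert-butyl esters (loss of isobutene) and hydrolysis of the acyl acetal through its oxocarbenium ion free the four acids and the tertiary alcohol without touching any stereocentre, the central ester or the lactone.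

**Compound list**

1 | (S)-malic acid, (2S)-2-hydroxybutanedioic acid | O[C@@H](CC(=O)O)C(=O)O | starting material
2 | di-tert-butyl (2S)-2-hydroxybutanedioate | O[C@@H](CC(=O)OC(C)(C)C)C(=O)OC(C)(C)C | intermediate
3 | tert-butyl bromoacetate | BrCC(=O)OC(C)(C)C | starting material
4 | dilithium alkoxide enolate of 2 | [Li+].[Li+].[O-][C@@H](C=C([O-])OC(C)(C)C)C(=O)OC(C)(C)C | intermediate (not isolated)
5 | tri-tert-butyl (1S,2R)-1-hydroxypropane-1,2,3-tricarboxylate, the (2S,3R)-isocitrate triester | O[C@H](C(=O)OC(C)(C)C)[C@@H](CC(=O)OC(C)(C)C)C(=O)OC(C)(C)C | intermediate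
6 | (3S)-2,5-dioxooxolan-3-yl trifluoroacetate | O=C1OC(=O)C[C@@H]1OC(=O)C(F)(F)F | intermediate (not isolated)
7 | (3S)-4-oxo-3-[(trifluoroacetyl)oxy]-4-[2-(trimethylsilyl)ethoxy]butanoic acid | FC(F)(F)C(=O)O[C@@H](CC(=O)O)C(=O)OCC[Si](C)(C)C | intermediate (not isolated)
8 | (3S)-3-hydroxy-4-oxo-4-[2-(trimethylsilyl)ethoxy]butanoic acid | O[C@@H](CC(=O)O)C(=O)OCC[Si](C)(C)C | intermediate
9 | 2-(trimethylsilyl)ethyl (2R,4S)-2-tert-butyl-6-oxo-1,3-dioxane-4-carboxylate (cis) | C[Si](C)(C)CCOC(=O)[C@@H]1CC(=O)O[C@H](C(C)(C)C)O1 | intermediate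
10 | 2-(trimethylsilyl)ethyl 4-bromo-2-tert-butyl-6-oxo-1,3-dioxane-4-carboxylate (acetal centre as in 9, both bromide epimers) | C[Si](C)(C)CCOC(=O)C1(Br)CC(=O)O[C@H](C(C)(C)C)O1 | intermediate (not isolated)
11 | 2-(trimethylsilyl)ethyl (2R)-2-tert-butyl-4-oxo-4H-1,3-dioxine-6-carboxylate | C[Si](C)(C)CCOC(=O)C1=CC(=O)O[C@H](C(C)(C)C)O1 | intermediate
12 | (2R)-2-tert-butyl-4-oxo-4H-1,3-dioxine-6-carboxylic acid | OC(=O)C1=CC(=O)O[C@H](C(C)(C)C)O1 | intermediate
13 | tri-tert-butyl (1S,2R)-1-{[(2R)-2-tert-butyl-4-oxo-4H-1,3-dioxine-6-carbonyl]oxy}propane-1,2,3-tricarboxylate | O=C(O[C@H](C(=O)OC(C)(C)C)[C@@H](CC(=O)OC(C)(C)C)C(=O)OC(C)(C)C)C1=CC(=O)O[C@H](C(C)(C)C)O1 | intermediate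
14 | pent-4-yn-1-ol | C#CCCCO | starting material
15 | 1-bromooct-2-yne | CCCCCC#CCBr | starting material
16 | trideca-4,7-diyn-1-ol | CCCCCC#CCC#CCCCO | intermediate
17 | (4Z,7Z)-trideca-4,7-dien-1-ol | CCCCC/C=C\C/C=C\CCCO | intermediate
18 | 1-phenyl-5-{[(4Z,7Z)-trideca-4,7-dien-1-yl]sulfanyl}-1H-tetrazole | CCCCC/C=C\C/C=C\CCCSc1nnnn1-c1ccccc1 | intermediate
19 | 1-phenyl-5-{[(4Z,7Z)-trideca-4,7-dien-1-yl]sulfonyl}-1H-tetrazole | CCCCC/C=C\C/C=C\CCCS(=O)(=O)c1nnnn1-c1ccccc1 | intermediate
20 | (5S)-5-(hydroxymethyl)oxolan-2-one | OC[C@@H]1CCC(=O)O1 | starting material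
21 | (2S)-5-oxooxolane-2-carbaldehyde | O=C[C@@H]1CCC(=O)O1 | intermediate
22 | potassium sulfonyl carbanion of 19 | [K+].CCCCC/C=C\C/C=C\CC[CH-]S(=O)(=O)c1nnnn1-c1ccccc1 | intermediate (not isolated)
23 | (5S)-5-[(1E,5Z,8Z)-tetradeca-1,5,8-trien-1-yl]oxolan-2-one | CCCCC/C=C\C/C=C\CC/C=C/[C@@H]1CCC(=O)O1 | intermediate
24 | lithium enolate of 23 | [Li+].CCCCC/C=C\C/C=C\CC/C=C/[C@@H]1CC=C([O-])O1 | intermediate (not isolated)
25 | tri-tert-butyl (1S,2R)-1-[({(2R,4R)-2-tert-butyl-6-oxo-4-[(3S,5S)-2-oxo-5-[(1E,5Z,8Z)-tetradeca-1,5,8-trien-1-yl]oxolan-3-yl]-1,3-dioxan-4-yl}carbonyl)oxy]propane-1,2,3-tricarboxylate | CCCCC/C=C\C/C=C\CC/C=C/[C@@H]1C[C@@H]([C@@]2(O[C@@H](C(C)(C)C)OC(=O)C2)C(=O)O[C@H](C(=O)OC(C)(C)C)[C@@H](CC(=O)OC(C)(C)C)C(=O)OC(C)(C)C)C(=O)O1 | intermediate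
26 | CNP0327249.2, (1S,2R)-1-({(2R)-3-carboxy-2-hydroxy-2-[(3S,5S)-2-oxo-5-[(1E,5Z,8Z)-tetradeca-1,5,8-trien-1-yl]oxolan-3-yl]propanoyl}oxy)propane-1,2,3-tricarboxylic acid | CCCCC/C=C\C/C=C\CC/C=C/[C@@H]1C[C@@H]([C@](O)(CC(=O)O)C(=O)O[C@H](C(=O)O)[C@@H](CC(=O)O)C(=O)O)C(=O)O1 | target

**Totals and risks**

Total step count: 15. Longest linear sequence: 7 steps (steps 3, 4, 5, 6, 7, 14, 15 from (S)-malic acid; the side-chain branch 8, 9, 10, 11, 13, 14, 15 is equally long).

The step most likely to fail is step 14. The enolate could attack the CH carbon of the dioxinone instead of the oxygen-bearing carbon, the addition could revert, or the adduct enolate could ring-open by β-elimination. The fallback sets out from 23 and comes back at 25. The lactone is converted with LiN(iPr)2 and tert-butyldimethylsilyl chloride (THF/DMPU, −78 °C) into the tert-butyldimethylsilyl ketene acetal F2, which is added to 13 in 5 M LiClO4 in Et2O (Mukaiyama–Michael addition). The lithium cation binds the most basic, vinylogous carbonyl and so directs attack to the oxygen-bearing carbon, and silyl transfer traps the product as the silylated adduct F3, which can neither revert nor eliminate. Dilute aqueous citric acid then gives 25.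

Second is step 5, a radical bromination on a substrate that has not been used in this reaction; the acetal C–H or the silylethyl group might compete. The fallback sets out from 9 and comes back at 11 by an ionic route. LiN(SiMe3)2 in THF at −78 °C removes a ring CH2 proton next to the ring carbonyl, and PhSeBr gives the phenylselanyl dioxanone F1, with selenium expected anti to the ester and therefore syn to the neighbouring hydrogen. H2O2 and pyridine in CH2Cl2 at 0 °C then form the selenoxide, which undergoes syn-elimination to the dioxinone 11.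

Third is step 15. Hydrolysis of the tert-butyl acyl acetal may need longer exposure to strong acid than the allylic lactone and the skipped diene tolerate. The fallback sets out from 25 and comes back at 26 in two stages. LiOH and H2O2 in THF/H2O at 0 °C attack the activated acyl-acetal carbonyl selectively, and the hemiacetal collapses with loss of pivalaldehyde. Na2SO3 quench and acidification to pH 3 (which also recloses any opened lactone) give the hydroxy acid triester F4. A short treatment with anhydrous CF3CO2H/CH2Cl2 (1:1, 0 °C, 1 h) then removes only the tert-butyl esters and gives 26.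

Further compounds
F1 | step 5 | 2-(trimethylsilyl)ethyl 2-tert-butyl-6-oxo-5-(phenylselanyl)-1,3-dioxane-4-carboxylate (acetal and ester-bearing centres as in 9) | C[Si](C)(C)CCOC(=O)[C@@H]1C([Se]c2ccccc2)C(=O)O[C@H](C(C)(C)C)O1
F2 | step 14 | tert-butyl(dimethyl){[(5S)-5-[(1E,5Z,8Z)-tetradeca-1,5,8-trien-1-yl]-4,5-dihydrofuran-2-yl]oxy}silane | CCCCC/C=C\C/C=C\CC/C=C/[C@@H]1CC=C(O[Si](C)(C)C(C)(C)C)O1
F3 | step 14 | O-tert-butyldimethylsilyl ketene acetal of 25 (6-silyloxy-4H-1,3-dioxine form, stereocentres as in 25) | CCCCC/C=C\C/C=C\CC/C=C/[C@@H]1C[C@@H]([C@@]2(O[C@@H](C(C)(C)C)OC(O[Si](C)(C)C(C)(C)C)=C2)C(=O)O[C@H](C(=O)OC(C)(C)C)[C@@H](CC(=O)OC(C)(C)C)C(=O)OC(C)(C)C)C(=O)O1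
F4 | step 15 | (3R)-3-hydroxy-3-[(3S,5S)-2-oxo-5-[(1E,5Z,8Z)-tetradeca-1,5,8-trien-1-yl]oxolan-3-yl]-4-oxo-4-{[(1S,2R)-1,2,3-tris(tert-butoxycarbonyl)propyl]oxy}butanoic acid | CCCCC/C=C\C/C=C\CC/C=C/[C@@H]1C[C@@H]([C@](O)(CC(=O)O)C(=O)O[C@H](C(=O)OC(C)(C)C)[C@@H](CC(=O)OC(C)(C)C)C(=O)OC(C)(C)C)C(=O)O1
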